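**Plan**

1. The last cut removes the three O-alkyl groups (two OMe, one OEt), so the free tetraphenol appears only at the end.
2. Ring A (the 2,4,6-trioxygenated phenyl ring) is cut at two ring bonds: acyl-bearing carbon to the C-OMe carbon, and C-OEt carbon to the neighbouring CH. This is possible because the acyl-bearing carbon of ring A lies between two C-O carbons with the third C-O carbon para to it, which is the pattern of a 1,1,3-trioxygenated butadiene joined to a β-alkoxy ynone that already holds the ketone.
3. The ynone is cut at the alkyne–carbonyl bond (Weinreb amide plus lithium ethoxyacetylide), and the chain at the CH2–ring B bond (B-alkyl Suzuki coupling of methyl undec-10-enoate with 2-bromoanisole).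
4. The diene comes from acetyl chloride and 1,1-dichloroethene through 4,4-dimethoxybut-3-en-2-one.
5. Forward order: ring B is joined to the C11 chain, the chain is capped as the ethoxy ynone, ring A is then built as the only ring formed in the route, and the ethers are cleaved.
6. Stereochemistry: the target has no stereocentre and no stereogenic double bond, so none has to be set.

Key step: step 7

**Route**

Step 1
Reactants: 1 methyl undec-10-enoate; 2 9-BBN (9-borabicyclo[3.3.1]nonane); 3 2-bromoanisole
Product: 5 methyl 11-(2-methoxyphenyl)undecanoate, via alkylborane 4 (not isolated)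
Conditions: 9-BBN (0.5 M in THF), 0 °C to rt; then 3, PdCl2(dppf) (3 mol %), K3PO4 (3 M aq), DMF, 65 °C
Reagents that add atoms: none
Why: 9-BBN should add to the terminal alkene with anti-Markovnikov selectivity without touching the ester, and the phosphate-activated B-alkyl borane should transmetalate to the arylpalladium bromide formed from 3 and zerovalent palladium (B-alkyl Suzuki–Miyaura coupling), the dppf ligand favouring reductive elimination over β-hydride elimination.

Step 2
Reactants: 5 methyl 11-(2-methoxyphenyl)undecanoate
Product: 6 N-methoxy-N-methyl-11-(2-methoxyphenyl)undecanamide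
Conditions: MeNH(OMe)·HCl (1.5 equiv), iPrMgCl (3 equiv), THF, −20 to 0 °C
Reagents that add atoms: N,O-dimethylhydroxylamine hydrochloride, CNOC.Cl
Why: The chloromagnesium amide of N,O-dimethylhydroxylamine, formed in the flask with iPrMgCl, should convert the methyl ester directly into the Weinreb amide (ester aminolysis), and the anisole and the saturated chain are inert to it.

Step 3
Reactants: 6 N-methoxy-N-methyl-11-(2-methoxyphenyl)undecanamide; 7 ethoxyacetylene
Product: 10 1-ethoxy-13-(2-methoxyphenyl)tridec-1-yn-3-one, via lithium ethoxyacetylide 8 (not isolated), via tetrahedral lithium adduct 9 (not isolated)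
Conditions: 7 (2 equiv), n-BuLi (1.9 equiv), THF, −78 °C; then 6, −78 to −30 °C; cold sat. aq NH4Cl
Reagents that add atoms: none
Why: Lithium ethoxyacetylide should add only once to the Weinreb amide because the chelated tetrahedral adduct 9 persists until the quench (Weinreb ketone synthesis), and the cold, nearly neutral quench spares the acid-labile alkynyl ether.

Step 4
Reactants: 11 acetyl chloride; 12 1,1-dichloroethene
Product: 14 4,4-dichlorobut-3-en-2-one, via 4,4,4-trichlorobutan-2-one 13 (not isolated)
Conditions: AlCl3 (1.1 equiv), CH2Cl2, 0 °C to rt; ice/aq HCl; distillation under reduced pressure (loss of HCl)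
Reagents that add atoms: none
Why: The acetylium ion generated with AlCl3 should add to the CH2 terminus of 1,1-dichloroethene with chloride capture of the cation (Friedel–Crafts-type acylation of an alkene), and the β-trichloromethyl ketone 13 then loses HCl to the conjugated dichlorovinyl ketone.

Step 5
Reactants: 14 4,4-dichlorobut-3-en-2-one
Product: 15 4,4-dimethoxybut-3-en-2-one
Conditions: NaOMe (2.05 equiv), MeOH, 0 °C to rt
Reagents that add atoms: sodium methoxide, [Na+].[O-]C
Why: Each vinylic chloride β to the ketone should be replaced by methoxide through conjugate addition–elimination (nucleophilic vinylic substitution), and holding the base at two equivalents guards against addition of a third methoxide to the keto ketene acetal.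

Step 6
Reactants: 15 4,4-dimethoxybut-3-en-2-one
Product: 16 1,1-dimethoxy-3-(trimethylsilyloxy)buta-1,3-diene
Conditions: TMSCl (1.3 equiv), Et3N (1.5 equiv), ZnCl2 (3 mol %), toluene, 40 °C; filtration under argon, distillation
Reagents that add atoms: chlorotrimethylsilane, C[Si](C)(C)Cl
Why: Soft enolisation of the acetyl CH3 (the only enolisable position) with Et3N and catalytic ZnCl2, followed by O-silylation, should give the cross-conjugated silyl dienol ether (silyl enol ether formation as used for 1-alkoxy-3-silyloxybutadienes).

Step 7
Reactants: 16 1,1-dimethoxy-3-(trimethylsilyloxy)buta-1,3-diene; 10 1-ethoxy-13-(2-methoxyphenyl)tridec-1-yn-3-one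
Product: 19 1-(2-ethoxy-4-hydroxy-6-methoxyphenyl)-11-(2-methoxyphenyl)undecan-1-one, via cyclohexadiene cycloadduct 17 (not isolated), via aryl silyl ether 18 (not isolated)
Conditions: 16 (2.5 equiv), toluene, 80 °C, sealed tube, argon; then 1 M HCl, THF, rt
Reagents that add atoms: none
Why: Proposed new method: the closest known reaction type is the [4+2] cycloaddition–aromatisation of 1,1-dialkoxy-3-silyloxybuta-1,3-dienes with acetylenic ketones and esters to resorcinol derivatives, here extended to a push–pull 1-alkoxyalkyn-3-one, in which the ethoxy group lowers the dienophilicity but leaves the alkyne carbon β to the ketone (the one bearing OEt) as the electrophilic site. The CH2 terminus of the silyl enol ether of 16 should bond to that β carbon and the ketene acetal carbon to the α carbon, either in one asynchronous Diels–Alder event or as a Michael addition followed by 6-exo-trig attack of the allenolate carbon on the dimethoxycarbenium ion, so that ring A closes as a six-membered carbocycle with both new C–C bonds made in this step and cyclohexa-1,4-diene 17 results. Vinylogous 1,4-elimination of methanol from the ketal carbon and the ring CH2 of 17, driven by aromatisation, should give aryl silyl ether 18, and dilute acid then removes the trimethylsilyl group to give phenol 19. No stereocentre is created. The step needs regioselectivity (acyl carbon between the OMe and OEt carbons, silyloxy carbon para to it) and chemoselectivity for the alkyne over the carbonyl group: the first is secured by the matching polarisation of the nucleophilic diene CH2 terminus and the ketone-polarised β carbon of 10, the second by working without a Lewis acid, and the temperature is held at 80 °C so that the ethoxyalkyne does not lose ethene by a retro-ene reaction.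

Step 8
Reactants: 19 1-(2-ethoxy-4-hydroxy-6-methoxyphenyl)-11-(2-methoxyphenyl)undecan-1-one
Product: 20 1-(2,4,6-trihydroxyphenyl)-11-(2-hydroxyphenyl)undecan-1-one
Conditions: BBr3 (8 equiv), CH2Cl2, −78 °C to rt; then ice/H2O
Reagents that add atoms: none
Why: BBr3 should complex each ether oxygen and bromide then dealkylates it by SN2 attack at methyl or ethyl (Lewis-acid ether cleavage), the two ethers ortho to the ketone being helped by chelation, while the aryl ketone and the saturated chain are inert and aqueous work-up frees the four phenols.

**Compound list**

1 | methyl undec-10-enoate | C=CCCCCCCCCC(=O)OC | starting material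
2 | 9-borabicyclo[3.3.1]nonane (9-BBN) | B1C2CCCC1CCC2 | starting material
3 | 2-bromoanisole | COc1ccccc1Br | starting material
4 | methyl 11-(9-borabicyclo[3.3.1]nonan-9-yl)undecanoate | COC(=O)CCCCCCCCCCB1C2CCCC1CCC2 | intermediate (not isolated)
5 | methyl 11-(2-methoxyphenyl)undecanoate | COC(=O)CCCCCCCCCCc1ccccc1OC | intermediate
6 | N-methoxy-N-methyl-11-(2-methoxyphenyl)undecanamide | CON(C)C(=O)CCCCCCCCCCc1ccccc1OC | intermediate
7 | ethoxyacetylene | CCOC#C | starting material
8 | lithium ethoxyacetylide | [Li]C#COCC | intermediate (not isolated)
9 | lithium 1-ethoxy-3-[methoxy(methyl)amino]-13-(2-methoxyphenyl)tridec-1-yn-3-olate | CCOC#CC(O[Li])(N(C)OC)CCCCCCCCCCc1ccccc1OC | intermediate (not isolated)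
10 | 1-ethoxy-13-(2-methoxyphenyl)tridec-1-yn-3-one | CCOC#CC(=O)CCCCCCCCCCc1ccccc1OC | intermediate
11 | acetyl chloride | CC(=O)Cl | starting material
12 | 1,1-dichloroethene | C=C(Cl)Cl | starting material
13 | 4,4,4-trichlorobutan-2-one | CC(=O)CC(Cl)(Cl)Cl | intermediate (not isolated)
14 | 4,4-dichlorobut-3-en-2-one | CC(=O)C=C(Cl)Cl | intermediate
15 | 4,4-dimethoxybut-3-en-2-one | CC(=O)C=C(OC)OC | intermediate
16 | 1,1-dimethoxy-3-(trimethylsilyloxy)buta-1,3-diene | COC(OC)=CC(=C)O[Si](C)(C)C | intermediate
17 | 1-[2-ethoxy-6,6-dimethoxy-4-(trimethylsilyloxy)cyclohexa-1,4-dien-1-yl]-11-(2-methoxyphenyl)undecan-1-one | CCOC1=C(C(=O)CCCCCCCCCCc2ccccc2OC)C(OC)(OC)C=C(O[Si](C)(C)C)C1 | intermediate (not isolated)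
18 | 1-[2-ethoxy-6-methoxy-4-(trimethylsilyloxy)phenyl]-11-(2-methoxyphenyl)undecan-1-one | CCOc1cc(O[Si](C)(C)C)cc(OC)c1C(=O)CCCCCCCCCCc1ccccc1OC | intermediate (not isolated)
19 | 1-(2-ethoxy-4-hydroxy-6-methoxyphenyl)-11-(2-methoxyphenyl)undecan-1-one | CCOc1cc(O)cc(OC)c1C(=O)CCCCCCCCCCc1ccccc1OC | intermediate
20 | 1-(2,4,6-trihydroxyphenyl)-11-(2-hydroxyphenyl)undecan-1-one | O=C(CCCCCCCCCCc1ccccc1O)c1c(O)cc(O)cc1O | target

**Step count and risks**

Total step count: 8 steps.
Longest linear sequence: 5 steps (steps 1, 2, 3, 7, 8 from methyl undec-10-enoate; the diene arm, steps 4, 5, 6, 7, 8, is equally long).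

Steps most likely to fail:

Step 7 (proposed new method). The push–pull alkyne may react so slowly that the diene is consumed by hydrolysis or oligomerisation first. Forcing the temperature may trigger retro-ene loss of ethene from the ethoxyalkyne, and the diene may attack the carbonyl group instead of the alkyne. The fallback uses known chemistry, gives up the ring construction and acylates a preformed ring A. It sets out from ester 5 and comes back to the route at target 20. Saponification of 5 (LiOH, THF/H2O, rt, then acidification) should give 11-(2-methoxyphenyl)undecanoic acid F1, and (COCl)2 with catalytic DMF in CH2Cl2 should give 11-(2-methoxyphenyl)undecanoyl chloride F2. Friedel–Crafts acylation of purchased 1,3,5-trimethoxybenzene (COc1cc(OC)cc(OC)c1) with AlCl3 in CH2Cl2 at 0 °C should give 1-(2,4,6-trimethoxyphenyl)-11-(2-methoxyphenyl)undecan-1-one F3. Any ortho demethylation by AlCl3 is harmless, since BBr3 under the conditions of step 8 then cleaves all four methyl ethers of F3 to give 20.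

Step 3. The N,O-dimethylhydroxylamine liberated at the quench may add in conjugate fashion to the new ynone, and the alkynyl ether may be hydrated to a β-keto ester during work-up or chromatography. The fallback avoids any amine and forms the ynone by oxidation under neutral conditions. It sets out from ester 5 and comes back at ynone 10. Partial reduction of 5 with iBu2AlH (CH2Cl2, −78 °C) should give 11-(2-methoxyphenyl)undecanal F4. Addition of lithium ethoxyacetylide 8 (THF, −78 °C, neutral work-up) should give racemic 1-ethoxy-13-(2-methoxyphenyl)tridec-1-yn-3-ol F5, and oxidation of this propargylic alcohol with activated MnO2 (CH2Cl2, rt) should give 10.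

Step 1. Oxidative addition into the electron-rich, ortho-substituted aryl bromide may be slow, so that protodeboronation of the alkylborane or β-hydride elimination at palladium competes, and the aqueous base may begin to hydrolyse the ester. The fallback reverses the polarity of the coupling. It sets out from 1 and 3 and comes back at ester 5. Radical anti-Markovnikov hydrobromination of 1 (HBr, dibenzoyl peroxide, hexane, 0 °C) should give methyl 11-bromoundecanoate F6. Magnesium insertion into 3 (Mg, THF) should give 2-methoxyphenylmagnesium bromide F7. Slow addition of F7 to F6 with Fe(acac)3 (5 mol %) and TMEDA in THF at 0 °C (iron-catalysed Kumada-type aryl–alkyl coupling, which tolerates the ester at this temperature) should give 5.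

Further compounds
F1 | step 7 | 11-(2-methoxyphenyl)undecanoic acid | OC(=O)CCCCCCCCCCc1ccccc1OC
F2 | step 7 | 11-(2-methoxyphenyl)undecanoyl chloride | ClC(=O)CCCCCCCCCCc1ccccc1OC
F3 | step 7 | 1-(2,4,6-trimethoxyphenyl)-11-(2-methoxyphenyl)undecan-1-one | COc1cc(OC)c(C(=O)CCCCCCCCCCc2ccccc2OC)c(OC)c1
F4 | step 3 | 11-(2-methoxyphenyl)undecanal | O=CCCCCCCCCCCc1ccccc1OC
F5 | step 3 | 1-ethoxy-13-(2-methoxyphenyl)tridec-1-yn-3-ol (racemic) | CCOC#CC(O)CCCCCCCCCCc1ccccc1OC
F6 | step 1 | methyl 11-bromoundecanoate | COC(=O)CCCCCCCCCCBr
F7 | step 1 | 2-methoxyphenylmagnesium bromide | COc1ccccc1[Mg]Br
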